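**Retrosynthetic overview**
1. Target 22 ⇐ aldehyde 21 (NaBH4) ⇐ protected diaryl ether 20 (acid). The CH2OH is carried as CHO because the CHO, together with the CO2Me, activates the ether-forming step.
2. Diaryl ether C–O bond of 20 ⇐ SNAr between ring B phenol 13 (fragment B, a phthalide) and ring A aryl fluoride 19 (fragment A).
3. Fragment B ⇐ methyl gallate 1. After acetonide formation, the key C–C bond (aryl–CH2, the future 4-methyl of the phthalide) is made by an intermolecular phenolic Mannich reaction with CH2O/Me2NH ortho to the free OH, then reduced to CH3. Bromination, ester reduction and lithiation/CO2 then close the lactone.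
4. Fragment A ⇐ 3-fluoro-5-methylphenol 14: para-bromination, MOM ether, lithiation/formylation between F and OMOM, Pd-catalysed methoxycarbonylation of the bromide.
5. Ring order: both benzene rings are bought; the dioxole (protecting) ring is formed first, then the lactone ring of the phthalide; the two aryl fragments are joined three steps from the end.

Assumption: the target SMILES contains no stereocentre or other stereogenic element, so the compound is achiral and no stereocontrol is needed.

**Fragment B (ring B phthalide)**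

Step 1
Reactants: 1 methyl gallate (methyl 3,4,5-trihydroxybenzoate)
Product: 2 methyl 7-hydroxy-2,2-dimethyl-1,3-benzodioxole-5-carboxylate
Conditions: 2,2-dimethoxypropane (3 equiv), p-TsOH·H2O (5 mol%), toluene, reflux, 4 Å MS
Reagents that add atoms: 2,2-dimethoxypropane, COC(C)(C)OC
Why: Acid-catalysed transketalisation (acetonide formation) of one vicinal phenol pair, where the symmetry of the gallate makes every mono-acetonide the same compound and leaves one free phenol, the future ether oxygen.

Step 2
Reactants: 2 methyl 7-hydroxy-2,2-dimethyl-1,3-benzodioxole-5-carboxylate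
Product: 3 methyl 6-[(dimethylamino)methyl]-7-hydroxy-2,2-dimethyl-1,3-benzodioxole-5-carboxylate
Conditions: aq. Me2NH (40%, 1.5 equiv), aq. CH2O (37%, 1.5 equiv), EtOH, 0 °C → 50 °C
Reagents that add atoms: formaldehyde, C=O; dimethylamine, CNC
Why: Intermolecular phenolic Mannich reaction, in which the iminium ion from CH2O and Me2NH is delivered through a hydrogen-bonded transition state to the only free position ortho to the phenol (C6) and forms the aryl–CH2 bond that becomes the ring B methyl group.

Step 3
Reactants: 3 methyl 6-[(dimethylamino)methyl]-7-hydroxy-2,2-dimethyl-1,3-benzodioxole-5-carboxylate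
Product: 4 1-[7-hydroxy-5-(methoxycarbonyl)-2,2-dimethyl-1,3-benzodioxol-6-yl]-N,N,N-trimethylmethanaminium iodide
Conditions: MeI (3 equiv), acetone, rt, dark; evaporate to dryness
Reagents that add atoms: iodomethane, CI
Why: Menshutkin N-quaternisation turns the amine into a trimethylammonium leaving group, while the neutral, hydrogen-bonded phenol is not methylated without base.

Step 4
Reactants: 4 1-[7-hydroxy-5-(methoxycarbonyl)-2,2-dimethyl-1,3-benzodioxol-6-yl]-N,N,N-trimethylmethanaminium iodide
Product: 6 methyl 7-hydroxy-2,2,6-trimethyl-1,3-benzodioxole-5-carboxylate, via ortho-quinone methide 5 (not isolated)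
Conditions: NaBH4 (3 equiv), DMF, 0 °C → rt; aq. NH4Cl
Reagents that add atoms: none
Why: Base-induced 1,4-elimination of NMe3 gives an ortho-quinone methide that is trapped by hydride in a conjugate reduction to leave a methyl group, while the methyl benzoate and the acetonide are inert to NaBH4 at room temperature.

Step 5
Reactants: 6 methyl 7-hydroxy-2,2,6-trimethyl-1,3-benzodioxole-5-carboxylate
Product: 7 methyl 7-(benzyloxy)-2,2,6-trimethyl-1,3-benzodioxole-5-carboxylate
Conditions: BnBr (1.2 equiv), K2CO3, DMF, rt
Reagents that add atoms: benzyl bromide, BrCc1ccccc1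
Why: Williamson etherification masks the phenol with a group that survives hydride and organolithium reagents and is later removed by hydrogenolysis without touching the acetonide.

Step 6
Reactants: 7 methyl 7-(benzyloxy)-2,2,6-trimethyl-1,3-benzodioxole-5-carboxylate
Product: 8 methyl 7-(benzyloxy)-4-bromo-2,2,6-trimethyl-1,3-benzodioxole-5-carboxylate
Conditions: NBS (1.05 equiv), MeCN, 0 °C → rt
Reagents that add atoms: N-bromosuccinimide, O=C1CCC(=O)N1Br
Why: Electrophilic aromatic bromination can only occur at the single remaining ring C–H, which is activated by the ortho dioxole oxygen and the para benzyloxy group.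

Step 7
Reactants: 8 methyl 7-(benzyloxy)-4-bromo-2,2,6-trimethyl-1,3-benzodioxole-5-carboxylate
Product: 9 [7-(benzyloxy)-4-bromo-2,2,6-trimethyl-1,3-benzodioxol-5-yl]methanol
Conditions: iBu2AlH (3 equiv), CH2Cl2, −78 → 0 °C; aq. KNaC4H4O6 work-up
Reagents that add atoms: none
Why: Hydride reduction of the ester with iBu2AlH gives the benzylic alcohol (the future lactone CH2–O) and leaves the aryl bromide, benzyl ether and acetonide intact.

Step 8
Reactants: 9 [7-(benzyloxy)-4-bromo-2,2,6-trimethyl-1,3-benzodioxol-5-yl]methanol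
Product: 12 5-(benzyloxy)-6,7-(isopropylidenedioxy)-4-methylisobenzofuran-1(3H)-one, via aryllithium alkoxide 10 (not isolated), via hydroxy acid 11 (not isolated)
Conditions: n-BuLi (2.2 equiv), THF, −78 °C; CO2 (g), −78 °C → rt; then 1 M HCl, rt
Reagents that add atoms: carbon dioxide, O=C=O
Why: Deprotonation of the alcohol and bromine–lithium exchange give an aryllithium that is carboxylated by CO2, and the resulting 2-(hydroxymethyl)benzoic acid lactonises on acidification to the phthalide with its carbonyl next to the dioxole oxygen.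

Step 9
Reactants: 12 5-(benzyloxy)-6,7-(isopropylidenedioxy)-4-methylisobenzofuran-1(3H)-one
Product: 13 5-hydroxy-6,7-(isopropylidenedioxy)-4-methylisobenzofuran-1(3H)-one (fragment B)
Conditions: H2 (1 atm), 10% Pd/C, EtOAc/MeOH, rt
Reagents that add atoms: none
Why: Catalytic hydrogenolysis cleaves only the benzyl ether and frees the phenol flanked by the methyl group and the dioxole oxygen.

**Fragment A (ring A aryl fluoride)**

Step 10
Reactants: 14 3-fluoro-5-methylphenol
Product: 15 4-bromo-3-fluoro-5-methylphenol
Conditions: NBS (1.0 equiv), MeCN, −10 → 0 °C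
Reagents that add atoms: N-bromosuccinimide, O=C1CCC(=O)N1Br
Why: Electrophilic bromination of a phenol with NBS in MeCN is para-selective, which puts bromine between F and CH3 at the carbon that will carry the ester.

Step 11
Reactants: 15 4-bromo-3-fluoro-5-methylphenol
Product: 16 2-bromo-1-fluoro-5-(methoxymethoxy)-3-methylbenzene
Conditions: MOMCl (1.3 equiv), iPr2NEt, CH2Cl2, 0 °C → rt
Reagents that add atoms: chloromethyl methyl ether, COCCl
Why: O-Alkylation gives a methoxymethyl ether that protects the phenol, directs the following metalation and is removed by acid at the end.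

Step 12
Reactants: 16 2-bromo-1-fluoro-5-(methoxymethoxy)-3-methylbenzene
Product: 18 3-bromo-2-fluoro-6-(methoxymethoxy)-4-methylbenzaldehyde, via aryllithium 17 (not isolated)
Conditions: LiN(iPr)2 (1.1 equiv), THF, −78 °C, 1 h; DMF, −78 → −40 °C; aq. NH4Cl
Reagents that add atoms: N,N-dimethylformamide, CN(C)C=O
Why: Directed ortho-metalation removes the most acidic ring proton, the one flanked by F and OMOM, with an amide base that does not exchange the aryl bromide, and DMF formylates the aryllithium.

Step 13
Reactants: 18 3-bromo-2-fluoro-6-(methoxymethoxy)-4-methylbenzaldehyde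
Product: 19 methyl 2-fluoro-3-formyl-4-(methoxymethoxy)-6-methylbenzoate (fragment A)
Conditions: CO (1 atm), MeOH (10 equiv), Pd(OAc)2 (5 mol%), Xantphos (6 mol%), Et3N, toluene, 70 °C
Reagents that add atoms: carbon monoxide, [C-]#[O+]; methanol, CO
Why: Palladium-catalysed alkoxycarbonylation, in which zerovalent palladium inserts into the C–Br bond, CO inserts and methanol cleaves the acyl complex, with the weak base and limited methanol chosen to spare the activated fluoride.

**Union and endgame**

Step 14
Reactants: 13 5-hydroxy-6,7-(isopropylidenedioxy)-4-methylisobenzofuran-1(3H)-one; 19 methyl 2-fluoro-3-formyl-4-(methoxymethoxy)-6-methylbenzoate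
Product: 20 methyl 3-formyl-2-{[6,7-(isopropylidenedioxy)-4-methyl-1-oxo-1,3-dihydroisobenzofuran-5-yl]oxy}-4-(methoxymethoxy)-6-methylbenzoate
Conditions: Cs2CO3 (1.5 equiv), DMF, 4 Å MS, 60–70 °C
Reagents that add atoms: none
Why: Nucleophilic aromatic substitution (SNAr), in which the fluoride is flanked by an ortho ester and an ortho aldehyde that both stabilise the Meisenheimer adduct, so the caesium phenoxide of 13 can displace it despite the crowding.

Step 15
Reactants: 20 methyl 3-formyl-2-{[6,7-(isopropylidenedioxy)-4-methyl-1-oxo-1,3-dihydroisobenzofuran-5-yl]oxy}-4-(methoxymethoxy)-6-methylbenzoate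
Product: 21 methyl 2-[(6,7-dihydroxy-4-methyl-1-oxo-1,3-dihydroisobenzofuran-5-yl)oxy]-3-formyl-4-hydroxy-6-methylbenzoate
Conditions: TFA/H2O (9:1), 0 °C → rt
Reagents that add atoms: none
Why: Acidolysis cleaves both acetal-type protecting groups (MOM ether and catechol acetonide) in one operation, while the methyl ester, lactone, diaryl ether and aldehyde are stable to aqueous TFA.

Step 16
Reactants: 21 methyl 2-[(6,7-dihydroxy-4-methyl-1-oxo-1,3-dihydroisobenzofuran-5-yl)oxy]-3-formyl-4-hydroxy-6-methylbenzoate
Product: 22 methyl 2-[(6,7-dihydroxy-4-methyl-1-oxo-1,3-dihydroisobenzofuran-5-yl)oxy]-4-hydroxy-3-(hydroxymethyl)-6-methylbenzoate (target, achiral)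
Conditions: NaBH4 (2 equiv), THF/MeOH, 0 °C, under Ar; aq. NH4Cl to pH ≈ 6
Reagents that add atoms: none
Why: Chemoselective borohydride reduction of the aldehyde at 0 °C leaves the methyl ester and the lactone untouched, and placing it last keeps the acid-sensitive ortho-hydroxybenzyl alcohol away from the deprotection.

**Compound list**
1 | methyl gallate (methyl 3,4,5-trihydroxybenzoate) | COC(=O)c1cc(O)c(O)c(O)c1 | starting material
2 | methyl 7-hydroxy-2,2-dimethyl-1,3-benzodioxole-5-carboxylate | COC(=O)c1cc(O)c2OC(C)(C)Oc2c1 | intermediate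
3 | methyl 6-[(dimethylamino)methyl]-7-hydroxy-2,2-dimethyl-1,3-benzodioxole-5-carboxylate | COC(=O)c1cc2OC(C)(C)Oc2c(O)c1CN(C)C | intermediate
4 | 1-[7-hydroxy-5-(methoxycarbonyl)-2,2-dimethyl-1,3-benzodioxol-6-yl]-N,N,N-trimethylmethanaminium iodide | COC(=O)c1cc2OC(C)(C)Oc2c(O)c1C[N+](C)(C)C.[I-] | intermediate
5 | ortho-quinone methide: methyl 2,2-dimethyl-6-methylidene-7-oxo-6,7-dihydro-1,3-benzodioxole-5-carboxylate | COC(=O)C1=CC2=C(OC(C)(C)O2)C(=O)C1=C | intermediate
6 | methyl 7-hydroxy-2,2,6-trimethyl-1,3-benzodioxole-5-carboxylate | COC(=O)c1cc2OC(C)(C)Oc2c(O)c1C | intermediate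
7 | methyl 7-(benzyloxy)-2,2,6-trimethyl-1,3-benzodioxole-5-carboxylate | COC(=O)c1cc2OC(C)(C)Oc2c(OCc3ccccc3)c1C | intermediate
8 | methyl 7-(benzyloxy)-4-bromo-2,2,6-trimethyl-1,3-benzodioxole-5-carboxylate | COC(=O)c1c(Br)c2OC(C)(C)Oc2c(OCc3ccccc3)c1C | intermediate
9 | [7-(benzyloxy)-4-bromo-2,2,6-trimethyl-1,3-benzodioxol-5-yl]methanol | OCc1c(Br)c2OC(C)(C)Oc2c(OCc3ccccc3)c1C | intermediate
10 | aryllithium alkoxide: lithium [7-(benzyloxy)-4-lithio-2,2,6-trimethyl-1,3-benzodioxol-5-yl]methanolate | [Li]OCc1c([Li])c2OC(C)(C)Oc2c(OCc3ccccc3)c1C | intermediate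
11 | hydroxy acid: 7-(benzyloxy)-5-(hydroxymethyl)-2,2,6-trimethyl-1,3-benzodioxole-4-carboxylic acid | OCc1c(C(=O)O)c2OC(C)(C)Oc2c(OCc3ccccc3)c1C | intermediate
12 | 5-(benzyloxy)-6,7-(isopropylidenedioxy)-4-methylisobenzofuran-1(3H)-one | Cc1c(OCc2ccccc2)c2OC(C)(C)Oc2c2C(=O)OCc12 | intermediate
13 | 5-hydroxy-6,7-(isopropylidenedioxy)-4-methylisobenzofuran-1(3H)-one (fragment B) | Cc1c(O)c2OC(C)(C)Oc2c2C(=O)OCc12 | intermediate
14 | 3-fluoro-5-methylphenol | Cc1cc(O)cc(F)c1 | starting material
15 | 4-bromo-3-fluoro-5-methylphenol | Cc1cc(O)cc(F)c1Br | intermediate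
16 | 2-bromo-1-fluoro-5-(methoxymethoxy)-3-methylbenzene | COCOc1cc(C)c(Br)c(F)c1 | intermediate
17 | aryllithium: [3-bromo-2-fluoro-6-(methoxymethoxy)-4-methylphenyl]lithium | COCOc1cc(C)c(Br)c(F)c1[Li] | intermediate
18 | 3-bromo-2-fluoro-6-(methoxymethoxy)-4-methylbenzaldehyde | COCOc1cc(C)c(Br)c(F)c1C=O | intermediate
19 | methyl 2-fluoro-3-formyl-4-(methoxymethoxy)-6-methylbenzoate (fragment A) | COCOc1cc(C)c(C(=O)OC)c(F)c1C=O | intermediate
20 | methyl 3-formyl-2-{[6,7-(isopropylidenedioxy)-4-methyl-1-oxo-1,3-dihydroisobenzofuran-5-yl]oxy}-4-(methoxymethoxy)-6-methylbenzoate | COCOc1cc(C)c(C(=O)OC)c(Oc2c(C)c3COC(=O)c3c3OC(C)(C)Oc23)c1C=O | intermediate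
21 | methyl 2-[(6,7-dihydroxy-4-methyl-1-oxo-1,3-dihydroisobenzofuran-5-yl)oxy]-3-formyl-4-hydroxy-6-methylbenzoate | COC(=O)c1c(C)cc(O)c(C=O)c1Oc1c(C)c2COC(=O)c2c(O)c1O | intermediate
22 | methyl 2-[(6,7-dihydroxy-4-methyl-1-oxo-1,3-dihydroisobenzofuran-5-yl)oxy]-4-hydroxy-3-(hydroxymethyl)-6-methylbenzoate (achiral) | COC(=O)c1c(C)cc(O)c(CO)c1Oc1c(C)c2c(c(O)c1O)C(=O)OC2 | target

**Step count and risks**
Total steps: 16. Longest linear sequence: 12 steps (steps 1–9 and 14–16, from methyl gallate); the fragment A branch is 4 steps (10–13).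

Steps most likely to fail:

Step 14 (SNAr to a diaryl ether with four ortho substituents). The doubly flanked fluoride 19 may react slowly, or its activated ester may be attacked by phenoxide or carbonate. The fallback inverts the order of ether formation and carbonylation and sets out from 13 and 18. The phenoxide of 13 displaces the fluoride of 18, which is activated by the ortho aldehyde and carries bromine in place of the electrophilic ester (Cs2CO3, DMSO, 90 °C). This gives 3-bromo-6-(methoxymethoxy)-4-methyl-2-{[6,7-(isopropylidenedioxy)-4-methyl-1-oxo-1,3-dihydroisobenzofuran-5-yl]oxy}benzaldehyde F1. Methoxycarbonylation of the aryl bromide of F1 (CO, MeOH, Pd(OAc)2, Xantphos, Et3N, 90 °C) comes back to the route at 20.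

Step 2 (regiochemistry of the Mannich reaction). Aminomethylation could compete at C4, para to the phenol. The fallback delivers the carbon intramolecularly and sets out from 2. Gassman ortho-alkylation (Me2S, N-chlorosuccinimide, CH2Cl2, −25 °C; then Et3N) passes through an aryloxysulfonium ylide whose [2,3]-sigmatropic shift can reach only the ortho carbon. It gives methyl 7-hydroxy-2,2-dimethyl-6-[(methylsulfanyl)methyl]-1,3-benzodioxole-5-carboxylate F2. Desulfurisation with Raney Ni in EtOH at reflux comes back to the route at 6, so steps 3 and 4 are skipped.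

Step 13 (carbonylation next to an SNAr-labile fluoride). Methanol may displace the fluoride once the ester is in place, or the hindered bromide may carbonylate slowly. The fallback introduces the ester by an organolithium route with the aldehyde masked and sets out from 18. HC(OMe)3, MeOH and cat. PPTS at rt give 3-bromo-2-fluoro-6-(methoxymethoxy)-4-methylbenzaldehyde dimethyl acetal F3. Bromine–lithium exchange (n-BuLi, THF, −78 °C) and quenching with ClCO2Me give methyl 3-(dimethoxymethyl)-2-fluoro-4-(methoxymethoxy)-6-methylbenzoate F4. PPTS in acetone/H2O at rt unmasks the aldehyde without cleaving the MOM ether and comes back to the route at 19.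

**Further compounds**
F1 | step 14 | 3-bromo-6-(methoxymethoxy)-4-methyl-2-{[6,7-(isopropylidenedioxy)-4-methyl-1-oxo-1,3-dihydroisobenzofuran-5-yl]oxy}benzaldehyde | COCOc1cc(C)c(Br)c(Oc2c(C)c3COC(=O)c3c3OC(C)(C)Oc23)c1C=O
F2 | step 2 | methyl 7-hydroxy-2,2-dimethyl-6-[(methylsulfanyl)methyl]-1,3-benzodioxole-5-carboxylate | COC(=O)c1cc2OC(C)(C)Oc2c(O)c1CSC
F3 | step 13 | 3-bromo-2-fluoro-6-(methoxymethoxy)-4-methylbenzaldehyde dimethyl acetal | COCOc1cc(C)c(Br)c(F)c1C(OC)OC
F4 | step 13 | methyl 3-(dimethoxymethyl)-2-fluoro-4-(methoxymethoxy)-6-methylbenzoate | COCOc1cc(C)c(C(=O)OC)c(F)c1C(OC)OC
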